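**Plan**
Target numbering: oxolane O1, C2 (aryl), C3 (CH2O–acyl), C4 (bearing the exocyclic carbinol), C5 (H2). The retrosynthesis cuts, in order, the coumarate ester C–O, the carbinol-carbon–aryl bond (aryllithium + lactone carbonyl), one CO2Et (decarboxylation), and then O1–C5 and C3–C4 together in one formal [3+2] step.
Enabling feature: O1–C2–C3 is the O–C–C of an aryl vinyl oxirane, and C3 becomes an allyl terminus once its CH2OH is masked as ethenyl. C5–C4 is the β,α pair of a methylenemalonate; one ester carbon is the future carbinol carbon, the other is a removable activating group.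
Forward: diene → oxirane → oxolane ring (key step) → temporary cis-fused γ-lactone ring between the C3 arm and the C4 carboxyl → lactone opened by aryllithium → ketone reduced → coumarate attached → silyl ethers removed.
Stereochemistry: both oxirane centres come from a Shi epoxidation (catalysis), C3 from double inversion in the key step, C4 from the forced cis fusion of the lactone, and the carbinol from Felkin–Anh hydride addition.

Key step: step 4

Remark: all three phenols are carried as triisopropylsilyl (TIPS) ethers, because hydrogenolysis or acid at the end would attack the cinnamate and the benzylic C–O bonds; ArT = 3-methoxy-4-(triisopropylsilyloxy)phenyl.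

Step 1
Reactants: 1 coniferaldehyde, (E)-3-(4-hydroxy-3-methoxyphenyl)prop-2-enal
Product: 2 (E)-3-(ArT)prop-2-enal
Conditions: i-Pr3SiCl, imidazole, DMF, 23 °C
Reagents that add atoms: triisopropylsilyl chloride, CC(C)[Si](Cl)(C(C)C)C(C)C
Why: Imidazole-promoted silyl ether formation at the phenol; the bulky TIPS ether is chosen to survive the ylide, the carbonate-buffered oxidation, hot LiCl/DMSO, organolithium and hydride reagents and to fall to fluoride at the end.

Step 2
Reactants: 2 (E)-3-(ArT)prop-2-enal
Product: 3 (E)-1-(ArT)buta-1,3-diene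
Conditions: Ph3PCH3Br, KOt-Bu, THF, 0 → 23 °C
Reagents that add atoms: methyltriphenylphosphonium bromide, C[P+](c1ccccc1)(c1ccccc1)c1ccccc1.[Br-]
Why: Wittig methylenation of the aldehyde with the non-stabilised ylide gives the terminal diene without touching the existing E double bond.

Step 3
Reactants: 3 (E)-1-(ArT)buta-1,3-diene
Product: 4 (2R,3R)-2-ethenyl-3-(ArT)oxirane (trans)
Conditions: D-fructose-derived Shi ketone (30 mol %), Oxone (2KHSO5·KHSO4·K2SO4), K2CO3, Bu4NHSO4 (cat.), MeCN–CH2(OMe)2 / aq. Na2B4O7 buffer (pH 10.5), 0 °C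
Reagents that add atoms: potassium peroxymonosulfate KHSO5 (the oxidant in Oxone; its oxygen reaches the product through the dioxirane), [K+].[O-]S(=O)(=O)OO
Why: Shi epoxidation: the chiral dioxirane attacks the electron-rich trans-disubstituted styrenyl double bond and leaves the monosubstituted vinyl group, and its spiro transition state should give the (2R,3R)-oxirane as it does with trans-β-methylstyrene, so both oxirane centres are set by catalysis in one event.

Step 4
Reactants: 4 (2R,3R)-2-ethenyl-3-(ArT)oxirane; 5 diethyl methylenemalonate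
Product: 6 diethyl (4S,5S)-4-ethenyl-5-(ArT)oxolane-3,3-dicarboxylate (ethenyl and aryl trans)
Conditions: Pd(PPh3)4 (5 mol %, zerovalent palladium), THF, 40 °C, 5 added slowly
Reagents that add atoms: none
Why: Zerovalent palladium ionises the allylic C–O bond of the vinyl oxirane with inversion to give a zwitterionic π-allylpalladium alkoxide; the benzylic alkoxide adds to the CH2 terminus of 5 (oxa-Michael addition, bond O1–C5 in target numbering) and the malonate carbanion so formed alkylates the neighbouring allyl terminus on the face away from palladium (bond C3–C4), which frees the catalyst. The closest known reaction type is the palladium-catalysed formal [3+2] cycloaddition of vinyl oxiranes with doubly activated alkenes. The oxolane is closed by an intramolecular Tsuji–Trost alkylation in the 5-exo mode at the internal allyl carbon, because attack at the CH2 terminus would need a seven-membered ring. The one new stereocentre, the ethenyl-bearing carbon, is fixed by the two inversions (net retention of the oxirane C–O geometry, hence ethenyl trans to aryl), and if the allyl faces exchange by a π–σ–π shift through the CH2 terminus the ring closure with aryl and ethenyl trans is still the less crowded one; the benzylic centre is not touched and the quaternary carbon carries two equal esters. The step needs capture of the alkoxide by 5 to outrun closure to a 2,5-dihydrofuran or hydride-shift isomerisation of the oxirane, and ring closure to outrun oligomerisation of 5, which the high electrophilicity of the gem-diester alkene, its slow addition and the intramolecular C–C bond formation should secure. Both helpers leave later: the ethenyl group is the masked C3 hydroxymethyl (step 5) and the second ester is only an activating group (step 6).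

Step 5
Reactants: 6 diethyl (4S,5S)-4-ethenyl-5-(ArT)oxolane-3,3-dicarboxylate
Product: 9 ethyl (3aR,4S,6aR)-4-(ArT)-1-oxotetrahydro-1H,3H-furo[3,4-c]furan-6a-carboxylate (cis-fused), via formyl diester 7 (not isolated), via hydroxymethyl diester 8 (not isolated)
Conditions: K2OsO4·2H2O (2 mol %, hexavalent osmium), NaIO4, 2,6-lutidine, 1,4-dioxane–H2O, 23 °C; extractive work-up; then NaBH4, EtOH, 0 → 23 °C
Reagents that add atoms: sodium periodate NaIO4 (terminal oxidant; supplies, through the osmium oxo ligands, the oxygen of the new C–O), [Na+].[O-]I(=O)(=O)=O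
Why: Lemieux–Johnson oxidative cleavage is used instead of ozonolysis to spare the electron-rich arene, the aldehyde is reduced at once with NaBH4, and the primary alkoxide then lactonises on the one ester that is cis to it, so the ring fusion can only be cis and the remaining ester sits on the convex face.

Step 6
Reactants: 9 ethyl (3aR,4S,6aR)-4-(ArT)-1-oxotetrahydro-1H,3H-furo[3,4-c]furan-6a-carboxylate
Product: 10 (3aR,4S,6aR)-4-(ArT)tetrahydro-1H,3H-furo[3,4-c]furan-1-one (cis-fused, aryl on the convex face)
Conditions: LiCl, H2O (2 equiv), DMSO, 140 °C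
Reagents that add atoms: none
Why: Krapcho dealkoxycarbonylation (chloride attack at the ethyl group, loss of CO2) gives the lactone enolate, and its protonation can only give the cis-fused bicycle, which sets C4 of the target cis to the C3 arm; opening of the enolate by β-alkoxide loss would be the reverse of a 5-endo-trig closure and is stereoelectronically disfavoured.

Step 7
Reactants: 11 4-bromo-2-methoxyphenol
Product: 12 (4-bromo-2-methoxyphenoxy)triisopropylsilane
Conditions: i-Pr3SiCl, imidazole, DMF, 23 °C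
Reagents that add atoms: triisopropylsilyl chloride, CC(C)[Si](Cl)(C(C)C)C(C)C
Why: The same silyl ether formation as in step 1; the para relationship of OSi and Br excludes a retro-Brook shift after the later lithiation.

Step 8
Reactants: 12 (4-bromo-2-methoxyphenoxy)triisopropylsilane; 10 (3aR,4S,6aR)-4-(ArT)tetrahydro-1H,3H-furo[3,4-c]furan-1-one
Product: 14 (3aR,4S,6aR)-1,4-bis(ArT)tetrahydro-1H,3H-furo[3,4-c]furan-1-ol (hemiketal), via aryllithium 13 (not isolated)
Conditions: 12, n-BuLi, THF, −78 °C; then 10, −78 °C; aq. NH4Cl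
Reagents that add atoms: none
Why: Bromine–lithium exchange followed by acyl addition of the aryllithium to the γ-lactone; the tetrahedral lithium alkoxide persists at −78 °C, so a second addition is not expected, and the product rests as the bicyclic hemiketal, which keeps the α-centre from epimerising.

Step 9
Reactants: 14 (3aR,4S,6aR)-1,4-bis(ArT)tetrahydro-1H,3H-furo[3,4-c]furan-1-ol
Product: 16 (S)-[(3R,4R,5S)-4-(hydroxymethyl)-5-(ArT)oxolan-3-yl](ArT)methanol, via hydroxy ketone 15 (not isolated)
Conditions: LiBH(s-Bu)3 (2.5 equiv), THF, −78 °C; aq. NH4Cl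
Reagents that add atoms: none
Why: Felkin–Anh reduction of the ring-opened ketone by the bulky hydride: with the larger ring carbon (the one bearing the CH2O–Li arm) anti to the incoming hydride and the ring OCH2 carbon gauche to the carbonyl oxygen, hydride should add to the face that gives the (S)-carbinol, and a lithium chelate between the carbonyl and the ring oxygen exposes the same face.

Step 10
Reactants: 17 p-coumaric acid, (E)-3-(4-hydroxyphenyl)prop-2-enoic acid
Product: 19 (E)-3-[4-(triisopropylsilyloxy)phenyl]prop-2-enoic acid, via silyl ester 18 (not isolated)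
Conditions: i-Pr3SiCl (2.3 equiv), imidazole, DMF, 23 °C; then K2CO3, MeOH–THF–H2O, 0 °C; acidify to pH 4
Reagents that add atoms: triisopropylsilyl chloride, CC(C)[Si](Cl)(C(C)C)C(C)C
Why: Silylation of both acidic OH groups, then carbonate-mediated hydrolysis of the much more labile silyl ester, leaves the phenol silyl ether and frees the acid for coupling.

Step 11
Reactants: 16 (S)-[(3R,4R,5S)-4-(hydroxymethyl)-5-(ArT)oxolan-3-yl](ArT)methanol; 19 (E)-3-[4-(triisopropylsilyloxy)phenyl]prop-2-enoic acid
Product: 20 [(2S,3R,4R)-4-[(S)-hydroxy(ArT)methyl]-2-(ArT)oxolan-3-yl]methyl (E)-3-[4-(triisopropylsilyloxy)phenyl]prop-2-enoate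
Conditions: N,N'-diisopropylcarbodiimide (DIC), DMAP (10 mol %), CH2Cl2, −20 → 0 °C
Reagents that add atoms: none
Why: Steglich esterification at low temperature acylates the unhindered primary alcohol in preference to the hindered secondary benzylic one, and the nearly neutral medium avoids cyclodehydration of the 1,4-diol.

Step 12
Reactants: 20 [(2S,3R,4R)-4-[(S)-hydroxy(ArT)methyl]-2-(ArT)oxolan-3-yl]methyl (E)-3-[4-(triisopropylsilyloxy)phenyl]prop-2-enoate
Product: 21 the target, [(2S,3R,4R)-2-(4-hydroxy-3-methoxyphenyl)-4-[(S)-hydroxy(4-hydroxy-3-methoxyphenyl)methyl]oxolan-3-yl]methyl (E)-3-(4-hydroxyphenyl)prop-2-enoate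
Conditions: Bu4NF, AcOH (1:1, 3.5 equiv), THF, 0 °C
Reagents that add atoms: none
Why: Fluoride-induced cleavage of the three aryl silyl ethers, buffered with acetic acid so that the phenoxides do not trigger quinone-methide formation at the benzylic positions, ester cleavage or acyl migration.

**Compound list**
1 | coniferaldehyde, (E)-3-(4-hydroxy-3-methoxyphenyl)prop-2-enal | COc1cc(/C=C/C=O)ccc1O | starting material
2 | (E)-3-[3-methoxy-4-(triisopropylsilyloxy)phenyl]prop-2-enal | COc1cc(/C=C/C=O)ccc1O[Si](C(C)C)(C(C)C)C(C)C | intermediate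
3 | (E)-1-[3-methoxy-4-(triisopropylsilyloxy)phenyl]buta-1,3-diene | COc1cc(/C=C/C=C)ccc1O[Si](C(C)C)(C(C)C)C(C)C | intermediate
4 | (2R,3R)-2-ethenyl-3-[3-methoxy-4-(triisopropylsilyloxy)phenyl]oxirane (trans) | C=C[C@H]1O[C@@H]1c1ccc(O[Si](C(C)C)(C(C)C)C(C)C)c(OC)c1 | intermediate
5 | diethyl methylenemalonate (diethyl 2-methylidenepropanedioate) | C=C(C(=O)OCC)C(=O)OCC | starting material
6 | diethyl (4S,5S)-4-ethenyl-5-[3-methoxy-4-(triisopropylsilyloxy)phenyl]oxolane-3,3-dicarboxylate (ethenyl and aryl trans) | CCOC(=O)C1(C(=O)OCC)CO[C@H](c2ccc(O[Si](C(C)C)(C(C)C)C(C)C)c(OC)c2)[C@H]1C=C | intermediate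
7 | diethyl (4S,5S)-4-formyl-5-[3-methoxy-4-(triisopropylsilyloxy)phenyl]oxolane-3,3-dicarboxylate (not isolated) | CCOC(=O)C1(C(=O)OCC)CO[C@H](c2ccc(O[Si](C(C)C)(C(C)C)C(C)C)c(OC)c2)[C@H]1C=O | intermediate
8 | diethyl (4R,5S)-4-(hydroxymethyl)-5-[3-methoxy-4-(triisopropylsilyloxy)phenyl]oxolane-3,3-dicarboxylate (not isolated) | CCOC(=O)C1(C(=O)OCC)CO[C@H](c2ccc(O[Si](C(C)C)(C(C)C)C(C)C)c(OC)c2)[C@H]1CO | intermediate
9 | ethyl (3aR,4S,6aR)-4-[3-methoxy-4-(triisopropylsilyloxy)phenyl]-1-oxotetrahydro-1H,3H-furo[3,4-c]furan-6a-carboxylate (cis-fused, ester on the convex face) | O=C1[C@@]2(C(=O)OCC)CO[C@H](c3ccc(O[Si](C(C)C)(C(C)C)C(C)C)c(OC)c3)[C@H]2CO1 | intermediate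
10 | (3aR,4S,6aR)-4-[3-methoxy-4-(triisopropylsilyloxy)phenyl]tetrahydro-1H,3H-furo[3,4-c]furan-1-one (cis-fused, aryl on the convex face) | O=C1[C@H]2CO[C@H](c3ccc(O[Si](C(C)C)(C(C)C)C(C)C)c(OC)c3)[C@H]2CO1 | intermediate
11 | 4-bromo-2-methoxyphenol | COc1cc(Br)ccc1O | starting material
12 | (4-bromo-2-methoxyphenoxy)triisopropylsilane | COc1cc(Br)ccc1O[Si](C(C)C)(C(C)C)C(C)C | intermediate
13 | [3-methoxy-4-(triisopropylsilyloxy)phenyl]lithium (not isolated) | COc1cc([Li])ccc1O[Si](C(C)C)(C(C)C)C(C)C | intermediate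
14 | (3aR,4S,6aR)-1,4-bis[3-methoxy-4-(triisopropylsilyloxy)phenyl]tetrahydro-1H,3H-furo[3,4-c]furan-1-ol (hemiketal, either configuration at C1) | COc1cc(C2(O)[C@H]3CO[C@H](c4ccc(O[Si](C(C)C)(C(C)C)C(C)C)c(OC)c4)[C@H]3CO2)ccc1O[Si](C(C)C)(C(C)C)C(C)C | intermediate
15 | [(3R,4R,5S)-4-(hydroxymethyl)-5-[3-methoxy-4-(triisopropylsilyloxy)phenyl]oxolan-3-yl][3-methoxy-4-(triisopropylsilyloxy)phenyl]methanone (ring-opened tautomer of 14, not isolated) | COc1cc(C(=O)[C@H]2CO[C@H](c3ccc(O[Si](C(C)C)(C(C)C)C(C)C)c(OC)c3)[C@H]2CO)ccc1O[Si](C(C)C)(C(C)C)C(C)C | intermediate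
16 | (S)-[(3R,4R,5S)-4-(hydroxymethyl)-5-[3-methoxy-4-(triisopropylsilyloxy)phenyl]oxolan-3-yl][3-methoxy-4-(triisopropylsilyloxy)phenyl]methanol | COc1cc([C@@H](O)[C@H]2CO[C@H](c3ccc(O[Si](C(C)C)(C(C)C)C(C)C)c(OC)c3)[C@H]2CO)ccc1O[Si](C(C)C)(C(C)C)C(C)C | intermediate
17 | p-coumaric acid, (E)-3-(4-hydroxyphenyl)prop-2-enoic acid | OC(=O)/C=C/c1ccc(O)cc1 | starting material
18 | triisopropylsilyl (E)-3-[4-(triisopropylsilyloxy)phenyl]prop-2-enoate (not isolated) | CC(C)[Si](C(C)C)(C(C)C)OC(=O)/C=C/c1ccc(O[Si](C(C)C)(C(C)C)C(C)C)cc1 | intermediate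
19 | (E)-3-[4-(triisopropylsilyloxy)phenyl]prop-2-enoic acid | OC(=O)/C=C/c1ccc(O[Si](C(C)C)(C(C)C)C(C)C)cc1 | intermediate
20 | [(2S,3R,4R)-4-[(S)-hydroxy[3-methoxy-4-(triisopropylsilyloxy)phenyl]methyl]-2-[3-methoxy-4-(triisopropylsilyloxy)phenyl]oxolan-3-yl]methyl (E)-3-[4-(triisopropylsilyloxy)phenyl]prop-2-enoate | COc1cc([C@@H](O)[C@H]2CO[C@H](c3ccc(O[Si](C(C)C)(C(C)C)C(C)C)c(OC)c3)[C@H]2COC(=O)/C=C/c2ccc(O[Si](C(C)C)(C(C)C)C(C)C)cc2)ccc1O[Si](C(C)C)(C(C)C)C(C)C | intermediate
21 | [(2S,3R,4R)-2-(4-hydroxy-3-methoxyphenyl)-4-[(S)-hydroxy(4-hydroxy-3-methoxyphenyl)methyl]oxolan-3-yl]methyl (E)-3-(4-hydroxyphenyl)prop-2-enoate | COc1cc([C@@H](O)[C@H]2CO[C@H](c3ccc(O)c(OC)c3)[C@H]2COC(=O)/C=C/c2ccc(O)cc2)ccc1O | target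

**Step count and risks**
Total step count: 12. Longest linear sequence: 10 steps (steps 1–6, 8, 9, 11, 12, from coniferaldehyde).

Step 4 (key step). The palladium-bound alkoxide may start anionic oligomerisation of the methylenemalonate. The allyl intermediate may also collapse before the acceptor is captured (closure to a 2,5-dihydrofuran, hydride shift to an enone), or allyl face exchange may erode the trans relationship. The fallback sets out from 4 and returns at 6, making the two bonds one after the other. Pd(PPh3)4-catalysed addition of acetic acid to 4 should give the 1,4-adduct (2E,4S)-4-hydroxy-4-(ArT)but-2-en-1-yl acetate F1, with the benzylic centre untouched. Amine-catalysed oxa-Michael addition of its hydroxyl to 5 (Et3N cat., CH2Cl2, 0 °C) should give the ether diethyl 2-({[(1S,2E)-4-acetoxy-1-(ArT)but-2-en-1-yl]oxy}methyl)propanedioate F2. Intramolecular Tsuji–Trost alkylation (Pd(PPh3)4, NaH, THF) then closes the oxolane to 6, with acetate as the leaving group. Each bond formation can then be optimised alone, and no free alkoxide meets the acceptor while the allyl cation is present.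

Step 3. The electron-rich benzylic, allylic oxirane may open hydrolytically or rearrange in the aqueous oxidant and on silica, or the dioxirane may discriminate the alkene faces insufficiently. The fallback sets out from 2 and returns at 4. Luche reduction (NaBH4, CeCl3·7H2O, MeOH) gives (E)-3-(ArT)prop-2-en-1-ol F3. Sharpless asymmetric epoxidation (Ti(Oi-Pr)4, D-(−)-diisopropyl tartrate, t-BuOOH, 4 Å sieves, CH2Cl2, −20 °C) gives [(2R,3R)-3-(ArT)oxiran-2-yl]methanol F4 under anhydrous conditions. Parikh–Doering oxidation (SO3·pyridine, DMSO, i-Pr2NEt) gives (2S,3R)-3-(ArT)oxirane-2-carbaldehyde F5, and Wittig methylenation (Ph3PCH3Br, KOt-Bu, THF) gives 4.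

Step 9. Facial selectivity may be poor if a chelate through the neighbouring lithium alkoxide competes with the Felkin–Anh approach, and the centre alpha to the ketone may epimerise in the ring-opened alkoxide. The fallback sets out from 14 (with 19) and returns at 20. Steglich acylation of 14 with 19 (DIC, DMAP, CH2Cl2) traps the ring-opened tautomer as the keto ester [(2S,3R,4R)-2-(ArT)-4-[3-methoxy-4-(triisopropylsilyloxy)benzoyl]oxolan-3-yl]methyl (E)-3-[4-(triisopropylsilyloxy)phenyl]prop-2-enoate F6. Noyori asymmetric transfer hydrogenation with RuCl[(S,S)-TsDPEN](p-cymene) (divalent ruthenium) and HCO2H–Et3N then sets the carbinol under catalyst control. This catalyst enantiomer reduces aryl alkyl ketones to the (S)-alcohols and leaves the cinnamate double bond alone, so 20 should result directly.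

**Further compounds**
F1 | step 4 | (2E,4S)-4-hydroxy-4-[3-methoxy-4-(triisopropylsilyloxy)phenyl]but-2-en-1-yl acetate | CC(=O)OC/C=C/[C@H](O)c1ccc(O[Si](C(C)C)(C(C)C)C(C)C)c(OC)c1
F2 | step 4 | diethyl 2-({[(1S,2E)-4-acetoxy-1-[3-methoxy-4-(triisopropylsilyloxy)phenyl]but-2-en-1-yl]oxy}methyl)propanedioate | CCOC(=O)C(CO[C@@H](/C=C/COC(C)=O)c1ccc(O[Si](C(C)C)(C(C)C)C(C)C)c(OC)c1)C(=O)OCC
F3 | step 3 | (E)-3-[3-methoxy-4-(triisopropylsilyloxy)phenyl]prop-2-en-1-ol | COc1cc(/C=C/CO)ccc1O[Si](C(C)C)(C(C)C)C(C)C
F4 | step 3 | [(2R,3R)-3-[3-methoxy-4-(triisopropylsilyloxy)phenyl]oxiran-2-yl]methanol | OC[C@H]1O[C@@H]1c1ccc(O[Si](C(C)C)(C(C)C)C(C)C)c(OC)c1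
F5 | step 3 | (2S,3R)-3-[3-methoxy-4-(triisopropylsilyloxy)phenyl]oxirane-2-carbaldehyde | O=C[C@H]1O[C@@H]1c1ccc(O[Si](C(C)C)(C(C)C)C(C)C)c(OC)c1
F6 | step 9 | [(2S,3R,4R)-2-[3-methoxy-4-(triisopropylsilyloxy)phenyl]-4-[3-methoxy-4-(triisopropylsilyloxy)benzoyl]oxolan-3-yl]methyl (E)-3-[4-(triisopropylsilyloxy)phenyl]prop-2-enoate | COc1cc(C(=O)[C@H]2CO[C@H](c3ccc(O[Si](C(C)C)(C(C)C)C(C)C)c(OC)c3)[C@H]2COC(=O)/C=C/c2ccc(O[Si](C(C)C)(C(C)C)C(C)C)cc2)ccc1O[Si](C(C)C)(C(C)C)C(C)C
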